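**Assumption:** compounds 1, 2 and 14 and all reagents are bought; the target is the 3R enantiomer encoded by the SMILES.

## Retrosynthetic overview

1. The target is cut at the ArCH2–C5 bond of the isochromanone. This gives phenol 13, which has one free ring carbon, and o-quinone methide 25, released from ammonium salt 24; the two halves are joined last by an intermolecular Michael addition.
2. Fragment A (chromone, 24): the pyranone ring comes from a Claisen condensation with ethyl acetate and cyclodehydration of an o-hydroxyaryl diketone whose other ortho oxygen is a methyl ether, so only one chromone can form. The acetyl group is put in by directed lithiation of the symmetric MOM ether of aldehyde 14, whose CHO carbon becomes the bridging CH2 (carried as CH2NMe2).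
3. Fragment B (isochromanone, 13): the lactone ring comes from carboxylation and lactonisation of an ortho-lithiated (R)-1-arylpropan-2-ol. The stereocentre comes from (R)-propylene oxide, and the C7 methyl from lithiation between the two methoxy groups.
4. Ring order: lactone ring of fragment B (step 5), pyranone ring of fragment A (step 11), then union of the two bicycles (step 14).

## Route

**Step 1**
Reactants: 1 1-bromo-3,5-dimethoxybenzene; 2 (2R)-2-methyloxirane
Product: 4 (2R)-1-(3,5-dimethoxyphenyl)propan-2-ol, via arylmagnesium bromide 3 (not isolated)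
Conditions: Mg, THF, reflux; CuBr·SMe2 (10 mol%), 2, −30 → 0 °C; then 1 M HCl
Reagents that add atoms: none
Why: Copper-catalysed SN2 opening of the epoxide by the aryl Grignard reagent occurs at the CH2 terminus, so the stereocentre of 2 is untouched and becomes C3 (R) of the target.

**Step 2**
Reactants: 4 (2R)-1-(3,5-dimethoxyphenyl)propan-2-ol
Product: 5 tert-butyl{[(2R)-1-(3,5-dimethoxyphenyl)propan-2-yl]oxy}dimethylsilane
Conditions: TBSCl, imidazole, DMF, rt
Reagents that add atoms: tert-butyldimethylsilyl chloride CC(C)(C)[Si](C)(C)Cl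
Why: Silyl ether protection masks the alcohol so that it neither directs the next lithiation nor is O-methylated.

**Step 3**
Reactants: 5 tert-butyl{[(2R)-1-(3,5-dimethoxyphenyl)propan-2-yl]oxy}dimethylsilane
Product: 7 tert-butyl{[(2R)-1-(3,5-dimethoxy-4-methylphenyl)propan-2-yl]oxy}dimethylsilane, via aryllithium 6 (not isolated)
Conditions: n-BuLi (1.3 equiv), THF, 0 °C → rt; MeI, −78 °C → rt; H2O
Reagents that add atoms: iodomethane CI
Why: Directed ortho-metalation takes the C–H flanked by both methoxy groups, the most acidic ring position, and the aryllithium is C-methylated by MeI.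

**Step 4**
Reactants: 7 tert-butyl{[(2R)-1-(3,5-dimethoxy-4-methylphenyl)propan-2-yl]oxy}dimethylsilane
Product: 8 {[(2R)-1-(2-bromo-3,5-dimethoxy-4-methylphenyl)propan-2-yl]oxy}(tert-butyl)dimethylsilane
Conditions: NBS (1.05 equiv), MeCN, 0 °C → rt, dark
Reagents that add atoms: N-bromosuccinimide O=C1CCC(=O)N1Br
Why: Electrophilic aromatic bromination gives one monobromide because the two free ring positions are equivalent and activated ortho/para by the methoxy groups.

**Step 5**
Reactants: 8 {[(2R)-1-(2-bromo-3,5-dimethoxy-4-methylphenyl)propan-2-yl]oxy}(tert-butyl)dimethylsilane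
Product: 12 (3R)-6,8-dimethoxy-3,7-dimethyl-3,4-dihydro-1H-isochromen-1-one, via aryllithium 9 (not isolated), via silyloxy acid 10 (not isolated), via hydroxy acid 11 (not isolated)
Conditions: n-BuLi (1.1 equiv), THF, −78 °C; CO2 (g), −78 °C → rt; then 2 M HCl (aq), THF, 40 °C
Reagents that add atoms: carbon dioxide O=C=O
Why: Bromine–lithium exchange and carboxylation place the carboxyl carbon ortho to the side chain, and aqueous acid then removes the silyl group and closes the lactone (acid-catalysed lactonisation) without breaking the carbinol C–O bond, so R is retained.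

**Step 6**
Reactants: 12 (3R)-6,8-dimethoxy-3,7-dimethyl-3,4-dihydro-1H-isochromen-1-one
Product: 13 (3R)-6,8-dihydroxy-3,7-dimethyl-3,4-dihydro-1H-isochromen-1-one
Conditions: BBr3 (5 equiv), CH2Cl2, −78 °C → rt; MeOH then H2O
Reagents that add atoms: none
Why: Lewis-acid aryl methyl ether cleavage removes both methyl groups (the C8 ether first, through chelation to the lactone carbonyl) under conditions the lactone and its stereocentre tolerate.

**Step 7**
Reactants: 14 4-hydroxy-2,6-dimethoxybenzaldehyde
Product: 15 2,6-dimethoxy-4-(methoxymethoxy)benzaldehyde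
Conditions: MOMCl, iPr2NEt, CH2Cl2, 0 °C → rt
Reagents that add atoms: chloromethyl methyl ether COCCl
Why: O-alkylation of the acidic para-formyl phenol installs a MOM ether that later directs lithiation and is removed by acid.

**Step 8**
Reactants: 15 2,6-dimethoxy-4-(methoxymethoxy)benzaldehyde
Product: 17 1-[2,6-dimethoxy-4-(methoxymethoxy)phenyl]-N,N-dimethylmethanamine, via iminium ion 16 (not isolated)
Conditions: Me2NH (2 M in THF), AcOH, NaBH(OAc)3, 1,2-dichloroethane, rt; H2O
Reagents that add atoms: dimethylamine CNC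
Why: Reductive amination turns the aldehyde carbon into a CH2NMe2 group that survives the coming base and acid steps and later serves as the leaving group for the quinone methide.

**Step 9**
Reactants: 17 1-[2,6-dimethoxy-4-(methoxymethoxy)phenyl]-N,N-dimethylmethanamine
Product: 19 1-{3-[(dimethylamino)methyl]-2,4-dimethoxy-6-(methoxymethoxy)phenyl}ethan-1-one, via aryllithium 18 (not isolated)
Conditions: n-BuLi (1.2 equiv), THF, 0 °C; MeC(O)N(OMe)Me, −78 → 0 °C; H2O
Reagents that add atoms: N-methoxy-N-methylacetamide CC(=O)N(C)OC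
Why: Directed ortho-metalation next to the MOM ether is unambiguous because the only two ring C–H positions are equivalent by symmetry, and Weinreb amide acylation stops at the methyl ketone.

**Step 10**
Reactants: 19 1-{3-[(dimethylamino)methyl]-2,4-dimethoxy-6-(methoxymethoxy)phenyl}ethan-1-one
Product: 20 1-{3-[(dimethylamino)methyl]-2,4-dimethoxy-6-(methoxymethoxy)phenyl}butane-1,3-dione
Conditions: NaH (3 equiv), EtOAc (10 equiv), THF, reflux; AcOH quench
Reagents that add atoms: ethyl acetate CCOC(C)=O
Why: Crossed Claisen condensation of the ketone enolate with ethyl acetate is driven to completion by deprotonation of the 1,3-diketone product.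

**Step 11**
Reactants: 20 1-{3-[(dimethylamino)methyl]-2,4-dimethoxy-6-(methoxymethoxy)phenyl}butane-1,3-dione
Product: 22 6-[(dimethylamino)methyl]-5,7-dimethoxy-2-methyl-4H-chromen-4-one, via free phenol diketone 21 (not isolated)
Conditions: 3 M HCl in MeOH, 50 °C; then NaHCO3 (aq)
Reagents that add atoms: none
Why: Acid cleaves the MOM acetal and the freed phenol cyclodehydrates onto the diketone (chromone cyclodehydration), and only one chromone can form because the other ortho oxygen is a methyl ether.

**Step 12**
Reactants: 22 6-[(dimethylamino)methyl]-5,7-dimethoxy-2-methyl-4H-chromen-4-one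
Product: 23 6-[(dimethylamino)methyl]-5-hydroxy-7-methoxy-2-methyl-4H-chromen-4-one
Conditions: BCl3 (3.5 equiv), CH2Cl2, −78 → 0 °C; MeOH, then NaHCO3 (aq)
Reagents that add atoms: none
Why: Chelation-controlled demethylation cleaves only the C5 methyl ether, because BCl3 bound to the C4 carbonyl reaches only that peri oxygen.

**Step 13**
Reactants: 23 6-[(dimethylamino)methyl]-5-hydroxy-7-methoxy-2-methyl-4H-chromen-4-one
Product: 24 1-(5-hydroxy-7-methoxy-2-methyl-4-oxo-4H-chromen-6-yl)-N,N,N-trimethylmethanaminium iodide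
Conditions: MeI (3 equiv), acetone, rt, dark; filter, wash with Et2O
Reagents that add atoms: iodomethane CI
Why: Menshutkin quaternisation turns the amine into a trimethylammonium leaving group so the quinone methide can be released under mild base.

**Step 14**
Reactants: 24 1-(5-hydroxy-7-methoxy-2-methyl-4-oxo-4H-chromen-6-yl)-N,N,N-trimethylmethanaminium iodide; 13 (3R)-6,8-dihydroxy-3,7-dimethyl-3,4-dihydro-1H-isochromen-1-one
Product: 26 (3R)-6,8-dihydroxy-5-[(5-hydroxy-7-methoxy-2-methyl-4-oxo-4H-chromen-6-yl)methyl]-3,7-dimethyl-3,4-dihydro-1H-isochromen-1-one, via o-quinone methide 25 (not isolated)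
Conditions: 13 (1.5 equiv), K2CO3 (2.5 equiv), DMF, 0 °C; slow addition of 24 in DMF; rt; 1 M HCl work-up
Reagents that add atoms: none
Why: Base-induced 1,4-elimination of NMe3 gives o-quinone methide 25, and the phenoxide of 13 adds to it in an intermolecular Michael addition through C5, its only free ring carbon, with rearomatisation making the C–C bond irreversible and no stereocentre formed or touched.

## Compound list

1 | 1-bromo-3,5-dimethoxybenzene | COc1cc(Br)cc(OC)c1 | starting material
2 | (2R)-2-methyloxirane ((R)-propylene oxide) | C[C@@H]1CO1 | starting material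
3 | (3,5-dimethoxyphenyl)magnesium bromide | COc1cc([Mg]Br)cc(OC)c1 | intermediate
4 | (2R)-1-(3,5-dimethoxyphenyl)propan-2-ol | C[C@@H](O)Cc1cc(OC)cc(OC)c1 | intermediate
5 | tert-butyl{[(2R)-1-(3,5-dimethoxyphenyl)propan-2-yl]oxy}dimethylsilane | C[C@@H](O[Si](C)(C)C(C)(C)C)Cc1cc(OC)cc(OC)c1 | intermediate
6 | {4-[(2R)-2-{[tert-butyl(dimethyl)silyl]oxy}propyl]-2,6-dimethoxyphenyl}lithium | C[C@@H](O[Si](C)(C)C(C)(C)C)Cc1cc(OC)c([Li])c(OC)c1 | intermediate
7 | tert-butyl{[(2R)-1-(3,5-dimethoxy-4-methylphenyl)propan-2-yl]oxy}dimethylsilane | C[C@@H](O[Si](C)(C)C(C)(C)C)Cc1cc(OC)c(C)c(OC)c1 | intermediate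
8 | {[(2R)-1-(2-bromo-3,5-dimethoxy-4-methylphenyl)propan-2-yl]oxy}(tert-butyl)dimethylsilane | C[C@@H](O[Si](C)(C)C(C)(C)C)Cc1cc(OC)c(C)c(OC)c1Br | intermediate
9 | {6-[(2R)-2-{[tert-butyl(dimethyl)silyl]oxy}propyl]-2,4-dimethoxy-3-methylphenyl}lithium | C[C@@H](O[Si](C)(C)C(C)(C)C)Cc1cc(OC)c(C)c(OC)c1[Li] | intermediate
10 | 6-[(2R)-2-{[tert-butyl(dimethyl)silyl]oxy}propyl]-2,4-dimethoxy-3-methylbenzoic acid | C[C@@H](O[Si](C)(C)C(C)(C)C)Cc1cc(OC)c(C)c(OC)c1C(=O)O | intermediate
11 | 6-[(2R)-2-hydroxypropyl]-2,4-dimethoxy-3-methylbenzoic acid | C[C@@H](O)Cc1cc(OC)c(C)c(OC)c1C(=O)O | intermediate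
12 | (3R)-6,8-dimethoxy-3,7-dimethyl-3,4-dihydro-1H-isochromen-1-one | C[C@@H]1Cc2cc(OC)c(C)c(OC)c2C(=O)O1 | intermediate
13 | (3R)-6,8-dihydroxy-3,7-dimethyl-3,4-dihydro-1H-isochromen-1-one | C[C@@H]1Cc2cc(O)c(C)c(O)c2C(=O)O1 | intermediate
14 | 4-hydroxy-2,6-dimethoxybenzaldehyde | COc1cc(O)cc(OC)c1C=O | starting material
15 | 2,6-dimethoxy-4-(methoxymethoxy)benzaldehyde | COCOc1cc(OC)c(C=O)c(OC)c1 | intermediate
16 | N-{[2,6-dimethoxy-4-(methoxymethoxy)phenyl]methylidene}-N-methylmethanaminium acetate | COCOc1cc(OC)c(C=[N+](C)C)c(OC)c1.CC(=O)[O-] | intermediate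
17 | 1-[2,6-dimethoxy-4-(methoxymethoxy)phenyl]-N,N-dimethylmethanamine | COCOc1cc(OC)c(CN(C)C)c(OC)c1 | intermediate
18 | {3-[(dimethylamino)methyl]-2,4-dimethoxy-6-(methoxymethoxy)phenyl}lithium | COCOc1cc(OC)c(CN(C)C)c(OC)c1[Li] | intermediate
19 | 1-{3-[(dimethylamino)methyl]-2,4-dimethoxy-6-(methoxymethoxy)phenyl}ethan-1-one | COCOc1cc(OC)c(CN(C)C)c(OC)c1C(C)=O | intermediate
20 | 1-{3-[(dimethylamino)methyl]-2,4-dimethoxy-6-(methoxymethoxy)phenyl}butane-1,3-dione | COCOc1cc(OC)c(CN(C)C)c(OC)c1C(=O)CC(C)=O | intermediate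
21 | 1-{3-[(dimethylamino)methyl]-6-hydroxy-2,4-dimethoxyphenyl}butane-1,3-dione | Oc1cc(OC)c(CN(C)C)c(OC)c1C(=O)CC(C)=O | intermediate
22 | 6-[(dimethylamino)methyl]-5,7-dimethoxy-2-methyl-4H-chromen-4-one | COc1cc2oc(C)cc(=O)c2c(OC)c1CN(C)C | intermediate
23 | 6-[(dimethylamino)methyl]-5-hydroxy-7-methoxy-2-methyl-4H-chromen-4-one | COc1cc2oc(C)cc(=O)c2c(O)c1CN(C)C | intermediate
24 | 1-(5-hydroxy-7-methoxy-2-methyl-4-oxo-4H-chromen-6-yl)-N,N,N-trimethylmethanaminium iodide | COc1cc2oc(C)cc(=O)c2c(O)c1C[N+](C)(C)C.[I-] | intermediate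
25 | 7-methoxy-2-methyl-6-methylidene-4H-chromene-4,5(6H)-dione (o-quinone methide) | C=C1C(OC)=CC2=C(C1=O)C(=O)C=C(C)O2 | intermediate
26 | (3R)-6,8-dihydroxy-5-[(5-hydroxy-7-methoxy-2-methyl-4-oxo-4H-chromen-6-yl)methyl]-3,7-dimethyl-3,4-dihydro-1H-isochromen-1-one | COc1cc2oc(C)cc(=O)c2c(O)c1Cc1c(O)c(C)c(O)c2c1C[C@@H](C)OC2=O | target

## Step count and risks

Total step count: 14. Longest linear sequence: 8 steps (steps 7–14, from 14 to 26). The fragment B branch is 6 steps (1–6) before the union.

**Step 14 (most at risk).** The phenoxide of 13 may be alkylated on oxygen or at the methyl-bearing C7, or 25 may attack C8 of another chromone. The fallback changes the quinone methide precursor and runs the addition without base. It sets out from 24: warming with NaOAc in AcOH at 60 °C traps 25 as the neutral, storable benzylic acetate (5-hydroxy-7-methoxy-2-methyl-4-oxo-4H-chromen-6-yl)methyl acetate F1. Heating this acetate with 13 (1.5 equiv) in toluene at 110 °C releases 25 slowly by loss of acetic acid, and the un-ionised phenol adds through C5 under hydrogen-bond guidance. The fallback comes back to the route at 26.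

**Step 9.** The hindered aryllithium 18 may deprotonate the Weinreb amide instead of adding to it. The fallback is a two-stage addition and oxidation. It sets out from 17: the same lithiation gives 18, which is quenched at −78 °C with acetaldehyde, a far more reactive electrophile, to give the racemic carbinol 1-{3-[(dimethylamino)methyl]-2,4-dimethoxy-6-(methoxymethoxy)phenyl}ethan-1-ol F2. Swern oxidation ((COCl)2, DMSO, Et3N, −78 °C) then gives the ketone, and the fallback comes back to the route at 19.

**Step 5.** Aryllithium 9 may be protonated, or the electron-rich acid 11 may decarboxylate in acid before the ring closes. The fallback is a palladium-catalysed cyclocarbonylation that never passes through a free benzoic acid. It sets out from 8: TBAF in THF at rt gives the bromo alcohol (2R)-1-(2-bromo-3,5-dimethoxy-4-methylphenyl)propan-2-ol F3. Pd(OAc)2 (5 mol%), Xantphos (6 mol%), CO (1 atm) and Et3N in toluene at 100 °C then close the lactone by intramolecular alkoxycarbonylation. The fallback comes back to the route at 12.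

## Further compounds

F1 | step 14 | (5-hydroxy-7-methoxy-2-methyl-4-oxo-4H-chromen-6-yl)methyl acetate | COc1cc2oc(C)cc(=O)c2c(O)c1COC(C)=O
F2 | step 9 | 1-{3-[(dimethylamino)methyl]-2,4-dimethoxy-6-(methoxymethoxy)phenyl}ethan-1-ol (racemic) | COCOc1cc(OC)c(CN(C)C)c(OC)c1C(C)O
F3 | step 5 | (2R)-1-(2-bromo-3,5-dimethoxy-4-methylphenyl)propan-2-ol | C[C@@H](O)Cc1cc(OC)c(C)c(OC)c1Br
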